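**Strategy.** Ring B is a masked 2-cyclohexenone: the C6 acetate and the C7=C8 alkene derive from a C6 ketone conjugated with C7=C8, so C6 and C8 are 1,5-related across the fusion bond C5–C10. The route rests on breaking C5–C10 and C7=C8 together, which opens rings A and B to one acyclic chain. In the key step fluoride releases a C5 enolate that adds to C10 of the activated alkene (ring A, quaternary C10), and the same ketone then condenses through C7 with the C8 keto group (ring B). The precursor is acyclic: a silyl enol ether at one end, and at the other a tetrasubstituted β,γ-unsaturated α-keto ester bearing the dienyl side chain and a chiral ester.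

Key step: step 8

Remark: atom labels C1–C20 follow labdane numbering of the target (ring A: C1–C5 and C10; ring B: C5–C10; side chain C11–C16; C17 on C8; C20 on C10). The sense of the auxiliary's facial bias at C10 cannot be predicted with certainty, so the enantiomer to use is chosen by trial, and the plan relies on removal of the unwanted ring-diastereomer at compound 14.

Step 1
Reactants: 1 mesityl oxide (4-methylpent-3-en-2-one); 2 (5-chloropent-1-yn-1-yl)trimethylsilane
Product: 4 {[4,4-dimethyl-9-(trimethylsilyl)non-2-en-8-yn-2-yl]oxy}tri(propan-2-yl)silane (E/Z mixture expected), via Grignard reagent 3 (not isolated)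
Conditions: Mg, THF, reflux; then CuBr·SMe2 (5 mol %), 1, THF, −40 °C; then i-Pr3SiOTf, −40 → 0 °C
Reagents that add atoms: triisopropylsilyl trifluoromethanesulfonate, CC(C)[Si](OS(=O)(=O)C(F)(F)F)(C(C)C)C(C)C
Why: Copper-catalysed conjugate addition of the Grignard reagent to the β,β-disubstituted enone builds the quaternary C4, and O-silylation of the resulting enolate stores it regiospecifically as the C5=C6 silyl enol ether.

Step 2
Reactants: 4 silyl enol ether with trimethylsilyl alkyne
Product: 5 [(4,4-dimethylnon-2-en-8-yn-2-yl)oxy]tri(propan-2-yl)silane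
Conditions: K2CO3 (0.2 equiv), MeOH/THF, 0 °C
Reagents that add atoms: none
Why: Base-catalysed methanolysis (protodesilylation) should cleave the unhindered alkynyl C–SiMe3 bond while the bulky triisopropylsilyl enol ether resists attack at silicon.

Step 3
Reactants: 6 8-phenylmenthol, 5-methyl-2-(2-phenylpropan-2-yl)cyclohexan-1-ol (the enantiomer that delivers the required C10 configuration in 14)
Product: 7 5-methyl-2-(2-phenylpropan-2-yl)cyclohexyl chloro(oxo)acetate
Conditions: (COCl)2 (3 equiv), CH2Cl2, 0 °C → rt; evaporation, used crude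
Reagents that add atoms: oxalyl chloride, ClC(=O)C(Cl)=O
Why: Acylation of the hindered secondary alcohol by excess oxalyl chloride stops at the half-ester acid chloride (esterification) and leaves the carbinol stereocentre untouched.

Step 4
Reactants: 5 terminal alkyne; 7 chlorooxoacetate
Product: 8 5-methyl-2-(2-phenylpropan-2-yl)cyclohexyl 8,8-dimethyl-2-oxo-10-{[tri(propan-2-yl)silyl]oxy}undec-9-en-3-ynoate
Conditions: CuI (5 mol %), Et3N (2 equiv), THF, 0 °C → rt
Reagents that add atoms: none
Why: Copper-catalysed acylation of the terminal alkyne by the acid chloride (acyl Sonogashira-type coupling through the copper acetylide) gives the alkynyl α-keto ester, the silyl enol ether being inert in the absence of a Lewis acid.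

Step 5
Reactants: 9 (2E)-3-methylpent-2-en-4-yn-1-ol
Product: 10 (2E)-3-methylpenta-2,4-dien-1-ol
Conditions: H2 (1 atm), Pd/CaCO3 poisoned with Pb(OAc)2, quinoline, EtOAc, rt
Reagents that add atoms: none
Why: Semi-hydrogenation of the terminal alkyne over lead-poisoned palladium (Lindlar reduction) stops at the vinyl group and leaves the (E)-trisubstituted alkene unchanged.

Step 6
Reactants: 10 (2E)-3-methylpenta-2,4-dien-1-ol
Product: 11 (2E)-1-bromo-3-methylpenta-2,4-diene
Conditions: PBr3 (0.4 equiv), Et2O, −20 °C; used at once
Reagents that add atoms: phosphorus tribromide, BrP(Br)Br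
Why: SN2 bromination of the primary allylic alcohol at low temperature gives the primary bromide with the (E)-alkene retained.

Step 7
Reactants: 8 alkynyl keto ester; 11 dienyl bromide
Product: 12 5-methyl-2-(2-phenylpropan-2-yl)cyclohexyl 4,8,8-trimethyl-3-[(2E)-3-methylpenta-2,4-dien-1-yl]-2-oxo-10-{[tri(propan-2-yl)silyl]oxy}undeca-3,9-dienoate (alkene isomers at the 3,4- and 9,10-double bonds of the chain expected)
Conditions: MeLi (2.1 equiv), CuI (1.05 equiv), THF/Et2O, −78 °C; 8, −78 °C; then 11 (2 equiv), HMPA, −78 → −20 °C
Reagents that add atoms: lithium dimethylcuprate (made in the flask from MeLi and CuI), [Li+].C[Cu-]C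
Why: Conjugate addition of the cuprate to the ynone places the C20 methyl group on C10 and the allenolate is C-alkylated at C9 by the allylic bromide (tandem conjugate addition–enolate alkylation); the geometry of the new C9=C10 bond is of no consequence because both carbons are reset in step 8.

Step 8
Reactants: 12 acyclic silyl enol ether keto ester
Product: 14 5-methyl-2-(2-phenylpropan-2-yl)cyclohexyl (1S,4aR,8aS)-5,5,8a-trimethyl-1-[(2E)-3-methylpenta-2,4-dien-1-yl]-4-oxo-1,4,4a,5,6,7,8,8a-octahydronaphthalene-2-carboxylate, via Michael adduct diketone 13 (not isolated)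
Conditions: Bu4NF (1.2 equiv), THF (0.01 M), −40 → 25 °C; pH 7 buffer at 0 °C; chromatography removes the diastereomer of opposite ring configuration
Reagents that add atoms: none
Why: Fluoride cleaves the silyl enol ether to the free C5 enolate, which adds to C10 of the tetrasubstituted β,γ-unsaturated α-keto ester (intramolecular Michael addition to 13); after proton transfer the methyl ketone enolises to C7, adds to the very electrophilic C8 keto group and loses water, so that C5–C10 and C7=C8 are formed in one operation. The closest known reaction type is the fluoride-triggered Mukaiyama–Michael addition coupled to the aldol condensation of a Robinson annulation. Ring A closes 6-exo-trig at C10, and ring B closes by a 6-(enolexo)-exo-trig aldol addition at C8 followed by E1cB dehydration. C10 is set in the Michael step under the influence of the 8-phenylmenthyl ester, whose phenyl ring covers one face of the keto ester–alkene unit, and the diastereomer of opposite ring configuration is removed at this stage; C5 lies next to the C6 ketone and should equilibrate to the trans ring fusion, and C9 should be protonated axially, anti to the C10 methyl group, which leaves the side chain equatorial. The step needs the enolate at C5 and not at C7 for the first bond, which the silyl enol ether laid down in step 1 secures, and it needs a single aldol mode, which is secured because C8 has no enolisable carbon on its ester side and only attack from C7 gives a six-membered ring.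

Step 9
Reactants: 14 bicyclic enone ester
Product: 15 (1S,4S,4aS,8aR)-3-(hydroxymethyl)-4a,8,8-trimethyl-4-[(2E)-3-methylpenta-2,4-dien-1-yl]-1,4,4a,5,6,7,8,8a-octahydronaphthalen-1-ol
Conditions: i-Bu2AlH (5 equiv), CH2Cl2, −78 → 0 °C; aqueous KNaC4H4O6 (potassium sodium tartrate)
Reagents that add atoms: none
Why: Hydride reduction should attack the C6 ketone in 1,2-fashion from the face opposite the axial C10 and C4 methyl groups, giving the axial C6 alcohol cis to the C10 methyl group, and should reduce the ester to the C17 alcohol with release of the auxiliary.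

Step 10
Reactants: 15 diol
Product: 16 target, [(1S,4S,4aS,8aR)-1-acetoxy-4a,8,8-trimethyl-4-[(2E)-3-methylpenta-2,4-dien-1-yl]-1,4,4a,5,6,7,8,8a-octahydronaphthalen-3-yl]methyl acetate
Conditions: Ac2O (4 equiv), DMAP (0.2 equiv), pyridine, CH2Cl2, rt
Reagents that add atoms: acetic anhydride, CC(=O)OC(C)=O
Why: DMAP-catalysed acylation should esterify both the primary allylic and the hindered axial secondary alcohol without touching the stereocentres or the diene.

**Compound list**

1 | mesityl oxide (4-methylpent-3-en-2-one) | CC(C)=CC(C)=O | starting material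
2 | (5-chloropent-1-yn-1-yl)trimethylsilane | C[Si](C)(C)C#CCCCCl | starting material
3 | [5-(trimethylsilyl)pent-4-yn-1-yl]magnesium chloride | C[Si](C)(C)C#CCCC[Mg]Cl | intermediate
4 | {[4,4-dimethyl-9-(trimethylsilyl)non-2-en-8-yn-2-yl]oxy}tri(propan-2-yl)silane (E/Z mixture) | CC(O[Si](C(C)C)(C(C)C)C(C)C)=CC(C)(C)CCCC#C[Si](C)(C)C | intermediate
5 | [(4,4-dimethylnon-2-en-8-yn-2-yl)oxy]tri(propan-2-yl)silane (E/Z mixture) | CC(O[Si](C(C)C)(C(C)C)C(C)C)=CC(C)(C)CCCC#C | intermediate
6 | 8-phenylmenthol, 5-methyl-2-(2-phenylpropan-2-yl)cyclohexan-1-ol (one enantiomer; hand of the auxiliary not drawn here or in its esters) | CC(C)(c1ccccc1)C1CCC(C)CC1O | starting material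
7 | 5-methyl-2-(2-phenylpropan-2-yl)cyclohexyl chloro(oxo)acetate | CC(C)(c1ccccc1)C1CCC(C)CC1OC(=O)C(Cl)=O | intermediate
8 | 5-methyl-2-(2-phenylpropan-2-yl)cyclohexyl 8,8-dimethyl-2-oxo-10-{[tri(propan-2-yl)silyl]oxy}undec-9-en-3-ynoate | CC(C)(c1ccccc1)C1CCC(C)CC1OC(=O)C(=O)C#CCCCC(C)(C)C=C(C)O[Si](C(C)C)(C(C)C)C(C)C | intermediate
9 | (2E)-3-methylpent-2-en-4-yn-1-ol | C#C/C(C)=C/CO | starting material
10 | (2E)-3-methylpenta-2,4-dien-1-ol | C=C/C(C)=C/CO | intermediate
11 | (2E)-1-bromo-3-methylpenta-2,4-diene | C=C/C(C)=C/CBr | intermediate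
12 | 5-methyl-2-(2-phenylpropan-2-yl)cyclohexyl 4,8,8-trimethyl-3-[(2E)-3-methylpenta-2,4-dien-1-yl]-2-oxo-10-{[tri(propan-2-yl)silyl]oxy}undeca-3,9-dienoate (alkene isomers at the 3,4- and 9,10-double bonds) | CC(C)(c1ccccc1)C1CCC(C)CC1OC(=O)C(=O)C(C/C=C(C)/C=C)=C(C)CCCC(C)(C)C=C(C)O[Si](C(C)C)(C(C)C)C(C)C | intermediate
13 | 5-methyl-2-(2-phenylpropan-2-yl)cyclohexyl (5E)-3-(2-acetyl-1,3,3-trimethylcyclohexyl)-6-methyl-2-oxoocta-5,7-dienoate (stereoisomers at the three new centres) | CC(C)(c1ccccc1)C1CCC(C)CC1OC(=O)C(=O)C(C/C=C(C)/C=C)C2(C)CCCC(C)(C)C2C(C)=O | intermediate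
14 | 5-methyl-2-(2-phenylpropan-2-yl)cyclohexyl (1S,4aR,8aS)-5,5,8a-trimethyl-1-[(2E)-3-methylpenta-2,4-dien-1-yl]-4-oxo-1,4,4a,5,6,7,8,8a-octahydronaphthalene-2-carboxylate | C=C/C(C)=C/C[C@@H]1C(C(=O)OC3CC(C)CCC3C(C)(C)c4ccccc4)=CC(=O)[C@@H]2C(C)(C)CCC[C@@]12C | intermediate
15 | (1S,4S,4aS,8aR)-3-(hydroxymethyl)-4a,8,8-trimethyl-4-[(2E)-3-methylpenta-2,4-dien-1-yl]-1,4,4a,5,6,7,8,8a-octahydronaphthalen-1-ol | C=C/C(C)=C/C[C@@H]1C(CO)=C[C@H](O)[C@@H]2C(C)(C)CCC[C@@]12C | intermediate
16 | [(1S,4S,4aS,8aR)-1-acetoxy-4a,8,8-trimethyl-4-[(2E)-3-methylpenta-2,4-dien-1-yl]-1,4,4a,5,6,7,8,8a-octahydronaphthalen-3-yl]methyl acetate (labdane numbering 5R,6S,9S,10S) | C=C/C(C)=C/C[C@@H]1C(COC(C)=O)=C[C@H](OC(C)=O)[C@@H]2C(C)(C)CCC[C@@]12C | target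

Total step count: 10. Longest linear sequence: 7 steps (steps 1, 2, 4, 7, 8, 9, 10).

**Steps most likely to fail**

Step 8. Attack at the fully substituted C10 may be slow. Proton transfer from the acidic γ-positions (C1, C20) to the enolate, and aldol addition of the resulting dienolate to the C6 ketone, can then run ahead of ring closure. The facial bias of the remote auxiliary at C10 may be weak, and long exposure to base can epimerise C9. The fallback sets out from 12 and comes back at 14. Compound 12 is treated with SnCl4 in CH2Cl2 at −78 °C. The tin-chelated syn-dicarbonyl is a much stronger acceptor and holds the phenyl ring of the auxiliary over one face, and the silyl enol ether adds through C5 to C10 (Mukaiyama–Michael addition) with loss of the silyl group as its chloride. Aqueous work-up gives diketone 13, which is now isolated. Pyrrolidine and acetic acid in benzene at 40 °C then close ring B by enamine aldol condensation to 14. The two bonds are then made in two operations, and this fallback makes no compound outside the list (F0).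

Step 7. The strongly basic allenolate may be protonated before it is alkylated, or the cuprate may add to the keto group. The fallback sets out from 8 and comes back at 14. The cuprate addition is quenched with NH4Cl to give the β-methyl enone keto ester F1. Its only acidic positions are the γ-carbons, so Cs2CO3 in DMF with 11 at 0 °C should alkylate the extended enolate at the α-carbon C9 and give the deconjugated keto ester F2 (deconjugative α-alkylation). Under the conditions of step 8 the terminal alkene of F2 moves back into conjugation through the same dienolate, and the Michael addition and aldol condensation deliver 14.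

Step 9. Hydride may be delivered in conjugate fashion to the doubly activated C7=C8 bond, or reduction of the hindered ester may stay incomplete. The fallback sets out from 14 and comes back at 15. Luche reduction (NaBH4, CeCl3·7H2O, MeOH, −78 °C) reduces only the ketone, from the same face, to the hydroxy ester F3, whose alkene is no longer doubly activated. LiAlH4 in Et2O at 0 °C then reduces the ester to 15 and releases the auxiliary.

**Further compounds**

F1 | step 7 | 5-methyl-2-(2-phenylpropan-2-yl)cyclohexyl 4,8,8-trimethyl-2-oxo-10-{[tri(propan-2-yl)silyl]oxy}undeca-3,9-dienoate | CC(C)(c1ccccc1)C1CCC(C)CC1OC(=O)C(=O)C=C(C)CCCC(C)(C)C=C(C)O[Si](C(C)C)(C(C)C)C(C)C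
F2 | step 7 | 5-methyl-2-(2-phenylpropan-2-yl)cyclohexyl 8,8-dimethyl-4-methylidene-3-[(2E)-3-methylpenta-2,4-dien-1-yl]-2-oxo-10-{[tri(propan-2-yl)silyl]oxy}undec-9-enoate | CC(C)(c1ccccc1)C1CCC(C)CC1OC(=O)C(=O)C(C/C=C(C)/C=C)C(=C)CCCC(C)(C)C=C(C)O[Si](C(C)C)(C(C)C)C(C)C
F0 | step 8 | none | none
F3 | step 9 | 5-methyl-2-(2-phenylpropan-2-yl)cyclohexyl (1S,4S,4aR,8aS)-4-hydroxy-5,5,8a-trimethyl-1-[(2E)-3-methylpenta-2,4-dien-1-yl]-1,4,4a,5,6,7,8,8a-octahydronaphthalene-2-carboxylate | C=C/C(C)=C/C[C@@H]1C(C(=O)OC3CC(C)CCC3C(C)(C)c4ccccc4)=C[C@H](O)[C@@H]2C(C)(C)CCC[C@@]12C
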